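## Structural features

Disydonol C is a diarylmethane: two benzene rings joined by one CH2 bridge, each carrying a phenolic hydroxyl ortho to a tertiary benzylic carbinol of the type C(OH)(CH3)(4-methylpentyl). Ring A is trisubstituted (carbinol at C1, bridge at C4, OH at C6); ring B is tetrasubstituted (bridge at C1', carbinol at C3', OH at C4', CH2OH at C6'), so the hydroxymethyl group is ortho to the bridge and para to the carbinol. The only stereocentres are the two carbinol carbons, both S; they are not neighbours but lie nine bonds apart across both rings and the bridge, so neither can direct the other. The fragile parts are the two ortho-hydroxyaryl tertiary carbinols (in acid they ionise toward ortho-quinone methide-type cations, then dehydrate, cyclise or racemise), the three benzylic C–O bonds (open to hydrogenolysis) and the free phenols. The real difficulty is absolute control at two remote, fully substituted carbons whose alkyl groups (methyl and a primary chain) differ only in length; the substitution pattern of ring B is a second, smaller problem. The key step uses the fact that each carbinol carbon carries a methyl group and an aromatic ring: removing the 4-methylpentyl group leaves an acetyl group on C1 of ring A and on C3' of ring B. These two aryl methyl ketones sit in like surroundings (each ortho to a protected phenol oxygen) and are insulated by the sp3 bridge, so one chiral reagent can treat both alike.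

## Logic of the disconnections

**19 ⇐ 18 ⇐ 17.** Only O–Si and O–CH2Ph bonds are cut: the primary alcohol is covered as a silyl ether in 18 and the two phenols as benzyl ethers in 17. Deprotection comes last because free phenols next to the carbinols make the molecule acid-labile, and because a magnesium phenoxide or alkoxide would disturb the chiral complex of the key step. Benzyl is preferred to silyl on the phenols: an ortho-silyloxy group can migrate to the new tertiary alkoxide and open a quinone-methide pathway, whereas a benzyl ether is inert. The demand on the forward steps is a neutral hydrogenolysis that spares three other benzylic C–O bonds, then a non-acidic desilylation.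

**17 ⇐ 14 + 16.** Both bonds between a carbinol carbon and the first CH2 of its chain are cut in one operation. This removes both stereocentres and twelve carbon atoms and leaves 14 and two equivalents of 16. The cut is placed there because aryl methyl ketones are the ketone class for which ligand-controlled Grignard addition is established, and the larger group then arrives as a simple nucleophile. The forward step must choose the Si face at both carbonyl groups under reagent control alone and must avoid enolisation and reduction.

**14 ⇐ 13 ⇐ 12 ⇐ 11 ⇐ 10.** No skeletal bond is cut. The two C=O groups of 14 go back to the secondary alcohols of 13, the silyl ether to the primary alcohol of 12, the ring B benzyl ether to the phenol of 11, and all four hydroxyl groups of 11 to the methyl ester, two ketones and aryl ester of 10. The detour through the alcohols is accepted because no hydride reduces an ester beside two aryl ketones. Reducing everything and re-oxidising the two secondary benzylic alcohols takes three operations where double ketal formation, reduction, silylation and ketal hydrolysis would take four, and the same hydride frees the ring B phenol for benzylation. The forward steps need phenol-selective alkylation, primary-selective silylation, and an oxidation that touches neither ethers nor bridge.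

**10 ⇐ 6 + 9.** The bridge is cut between its CH2 and C4 of ring A, giving the benzylic bromide 6 and the arylboronic ester 9. This is the most convergent cut: two fragments of similar size, each already carrying its acetyl group. The coupling must tolerate two ketones and two esters and must not hydrolyse the benzylic bromide or the aryl ester before it reacts.

**6 ⇐ 5 ⇐ 4 ⇐ 2 ⇐ 1.** The C–Br bond of 6, the aryl O–acyl bond of 5, the ring-to-acetyl bond at C3' of 4 and the ester O–CH3 bond of 2 are cut in turn. The order is the point. The radical bromination is placed while the molecule holds no benzyl ether, no silyloxymethyl group and no ketal, since each of those has C–H bonds weaker than the aryl methyl group and would be attacked first. For that reason the ring B phenol travels as a pivalate through 5, 6 and 10, and the ester is reduced only after the coupling. The acyl migration must go to the ring carbon between the phenol oxygen and the unsubstituted CH; the para position is blocked by the methyl group and the other ortho position is crowded by the ester.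

**9 ⇐ 8 ⇐ 7 and 16 ⇐ 15.** The C–B bond of 9 goes back to the C–Br bond of 8, the benzyl ether of 8 to the phenol of 7, and the C–Mg bond of 16 to the C–Br bond of 15. These cuts only demand that the methyl ketone survive a borylation under weak base.

## Other disconnections considered

**Alternative 1:** Ring B is cut at C3'–C4' and C1'–C2'. The cycloadduct A1 (ring B at the methyl benzoate stage, both phenol/carbinol pairs bridged by diisopropylsilylene groups) would come from the tethered precursor A3. In A3 the tertiary alkynol A2 is tied through O–Si–O to C3 of a 2-pyrone that carries the ring A benzyl group at C6 and the ester at C5. On heating, the alkyne of A3 should add across pyrone C3 and C6 (intramolecular Diels–Alder), and loss of CO2 from the bicyclic adduct should give the benzene ring together with a six-membered dioxasiline.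
- In its favour: the tether fixes the substitution pattern of ring B, so no regiochemical question of the Fries kind arises; on this point it is the better plan. The C3' stereocentre arrives intact in A2 and, being fully substituted, cannot be lost on heating. The silylene bridges guard the acid-labile phenol/carbinol pairs and would fall to fluoride in one operation, which is at least the equal of benzyl ether hydrogenolysis.
- Against it here: only ring B is built. The ring A stereocentre must already be present, so two unrelated stereo-setting operations are needed. A2 itself requires enantioselective alkynylation of a methyl alkyl ketone carbonyl flanked by two very similar alkyl groups, or a resolution. The oxygenated pyrone half of A3 needs several steps, pyrone–alkyne cycloadditions need high temperatures at which tertiary silyloxy groups may eliminate, and the ester of A1 still has to be reduced afterwards.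
- Comparison: structurally both plans reach the full skeleton. Mechanistically this one is a substrate-bound pericyclic event with secure regiochemistry but no stereochemical gain, while the chosen plan creates both centres in one reagent-controlled step. In step economy the chosen plan should be clearly shorter.

**Alternative 2:** Both phenolic C–O bonds are cut. The bis-deoxy diol A5 (no phenols, CH2OH as silyl ether) would be converted into its bis(diethylhydrosilyl) ether A6. With [Ir(cod)OMe]2, 1,10-phenanthroline and norbornene as hydrogen acceptor, A6 should silylate the ortho C–H bonds at C6 and C4' to give the bis(benzoxasilole) A4. Tamao–Fleming oxidation of the two aryl C–Si bonds and desilylation would finish the synthesis.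
- In its favour: no phenol protecting group is needed at any stage. The bis-deoxy diketone A7 that stands behind A5 has no ortho substituent and is a better-precedented substrate for ligand-controlled Grignard addition than 14; on this point the alternative is the better plan. The front end would be shorter (no Fries step, no pivalate, no benzyl ethers). Regiochemistry is inherent: the two ortho positions of ring A are equivalent, and on ring B C4' is open while C2' is wedged between two substituents.
- Against it here: it does not solve the stereochemical problem; A5 still needs the same double asymmetric addition, now on A7. It then adds three operations on the most valuable intermediate. Two hindered tertiary silyl ethers must each direct a C–H silylation to completion and two aryl–silicon bonds must each be oxidised, or mixtures of partly oxygenated products result. The basic peroxide of the oxidation meets the sensitive ortho-hydroxyaryl carbinols as they form.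
- Comparison: equal in the stereo-setting mechanism; better in substrate fit and front-end length; worse in late-stage risk. Overall step count would be similar.

**Alternative 3:** Both aryl–carbinol bonds are cut. The carbenoid made from the (S)-configured secondary benzoate A9 with s-BuLi and N,N,N',N'-tetramethylethylenediamine would add to both boron atoms of the diarylmethane bis(arylboronic ester) A10. Each ate complex would undergo 1,2-aryl migration with loss of the benzoate to give the bis(tertiary boronic ester) A8, and oxidation with retention would give 17.
- In its favour: the step is stereospecific. Both centres derive from one secondary alcohol derivative of known configuration, so the outcome does not depend on telling methyl from a primary chain at a carbonyl face; in predictability of the absolute configuration it is the better plan. It is also two-directional, like the chosen plan.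
- Against it here: lithiation of the unactivated dialkyl benzoate A9 gives a thermally delicate carbenoid. Ate-complex formation at the ortho-benzyloxy arylboronic esters of A10 is hindered and may be reversible, which would cost conversion and enantiopurity at two sites per molecule. The organolithium meets an acidic diarylmethane CH2 and benzylic ethers. A10 is awkward to reach, since the bridge is best made by a boron-based coupling and two further C–B bonds must then be installed. A9 needs its own enantioselective preparation (asymmetric reduction or resolution), and an oxidation step is added.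
- Comparison: equal in the protected skeleton reached and in the two-directional logic; better in stereochemical certainty; worse in step count and in the demands on reagents. The complementary polarity, the benzylic bis(carbamate) F2 combined with the alkylboronic ester F3, is kept as the reserve for the key step.

Key step: step 13

Assumption: the (R,R)-antipode of the ligand 2,4-di-tert-butyl-6-({[(1R,2R)-2-(dimethylamino)cyclohexyl](methyl)amino}methyl)phenol (SMILES CN(C)[C@@H]1CCCC[C@H]1N(C)Cc1cc(C(C)(C)C)cc(C(C)(C)C)c1O) is taken as the one that sends the alkyl group to the Si face of an aryl methyl ketone. This sense has to be confirmed on a simple ortho-alkoxy aryl methyl ketone first; if it is opposite, the (S,S)-antipode is used with no other change. The ligand is a known, recoverable reagent and its preparation is not counted as a step.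

## Route

Step 1
Reactants: 1 5-hydroxy-2-methylbenzoic acid
Product: 2 methyl 5-hydroxy-2-methylbenzoate
Conditions: MeOH, H2SO4 (cat.), reflux
Reagents that add atoms: methanol, CO
Why: Fischer esterification leaves the phenol untouched; the ester is wanted because it survives the Lewis acid of step 2 and later keeps the bromomethyl compound from closing to a phthalide as the free acid would.

Step 2
Reactants: 2 methyl 5-hydroxy-2-methylbenzoate
Product: 4 methyl 4-acetyl-5-hydroxy-2-methylbenzoate, via aryl acetate 3 (not isolated)
Conditions: AcCl, 1,2-dichlorobenzene, 60 °C; then AlCl3, 130 °C; aq. HCl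
Reagents that add atoms: acetyl chloride, CC(=O)Cl
Why: O-acetylation followed by AlCl3-promoted Fries rearrangement; the para position is blocked by the methyl group and C6 is squeezed between the oxygen and the ester, so the acyl group should enter at C4 and end as the chelated ortho-hydroxy ketone.

Step 3
Reactants: 4 methyl 4-acetyl-5-hydroxy-2-methylbenzoate
Product: 5 methyl 4-acetyl-2-methyl-5-(pivaloyloxy)benzoate
Conditions: PivCl, Et3N, DMAP (cat.), CH2Cl2, 0 to 23 °C
Reagents that add atoms: pivaloyl chloride, CC(C)(C)C(=O)Cl
Why: DMAP-catalysed acylation of the hydrogen-bonded phenol; a pivalate has no weak C–H bond for the radical step, resists the mild aqueous base of the coupling better than an acetate, and is later removed by the same hydride that reduces the ester.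

Step 4
Reactants: 5 methyl 4-acetyl-2-methyl-5-(pivaloyloxy)benzoate
Product: 6 methyl 4-acetyl-2-(bromomethyl)-5-(pivaloyloxy)benzoate
Conditions: NBS, AIBN (cat.), PhCF3, 80 °C
Reagents that add atoms: N-bromosuccinimide, O=C1CCC(=O)N1Br
Why: Wohl–Ziegler bromination; at this stage the aryl methyl group is the only benzylic C–H site in the molecule (no benzyl ether, silyloxymethyl group or ketal is present yet), and a radical chain at low bromine concentration favours it over the acetyl methyl group.

Step 5
Reactants: 7 1-(4-bromo-2-hydroxyphenyl)ethanone
Product: 8 1-[2-(benzyloxy)-4-bromophenyl]ethanone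
Conditions: BnBr, K2CO3, DMF, 60 °C
Reagents that add atoms: benzyl bromide, BrCc1ccccc1
Why: Williamson etherification of the phenoxide; the benzyl ether tolerates the couplings, hydride, oxidation and Grignard steps and is removed at the end without acid.

Step 6
Reactants: 8 1-[2-(benzyloxy)-4-bromophenyl]ethanone
Product: 9 1-[2-(benzyloxy)-4-(4,4,5,5-tetramethyl-1,3,2-dioxaborolan-2-yl)phenyl]ethanone
Conditions: B2pin2, Pd(dppf)Cl2 (cat.), KOAc, 1,4-dioxane, 90 °C
Reagents that add atoms: bis(pinacolato)diboron, CC1(C)OB(OC1(C)C)B1OC(C)(C)C(C)(C)O1
Why: Miyaura borylation of the aryl bromide; the weak base KOAc leaves the methyl ketone and the benzyl ether alone.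

Step 7
Reactants: 6 methyl 4-acetyl-2-(bromomethyl)-5-(pivaloyloxy)benzoate; 9 1-[2-(benzyloxy)-4-(4,4,5,5-tetramethyl-1,3,2-dioxaborolan-2-yl)phenyl]ethanone
Product: 10 methyl 4-acetyl-2-{[4-acetyl-3-(benzyloxy)phenyl]methyl}-5-(pivaloyloxy)benzoate
Conditions: Pd(dppf)Cl2 (cat.), K3PO4, THF/H2O (10:1), 60 °C
Reagents that add atoms: none
Why: Suzuki–Miyaura coupling of a benzylic bromide with an arylboronic ester forms the aryl–CH2 bond of the bridge; oxidative addition at the benzylic C–Br bond is fast, no beta-hydrogen is available, and the ketones, ester, pivalate and benzyl ether should tolerate the mild base.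

Step 8
Reactants: 10 methyl 4-acetyl-2-{[4-acetyl-3-(benzyloxy)phenyl]methyl}-5-(pivaloyloxy)benzoate
Product: 11 4-{[3-(benzyloxy)-4-(1-hydroxyethyl)phenyl]methyl}-2-(1-hydroxyethyl)-5-(hydroxymethyl)phenol (mixture of stereoisomers at both CH(OH)CH3 carbons)
Conditions: LiAlH4, THF, 0 to 23 °C; aq. potassium sodium tartrate
Reagents that add atoms: none
Why: Hydride reduction takes the methyl ester to the hydroxymethyl group and both ketones to secondary alcohols and cleaves the pivalate in one operation; the two new secondary carbinol centres form without control, which is harmless because both are oxidised back in step 11.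

Step 9
Reactants: 11 4-{[3-(benzyloxy)-4-(1-hydroxyethyl)phenyl]methyl}-2-(1-hydroxyethyl)-5-(hydroxymethyl)phenol
Product: 12 [5-(benzyloxy)-2-{[3-(benzyloxy)-4-(1-hydroxyethyl)phenyl]methyl}-4-(1-hydroxyethyl)phenyl]methanol (mixture of stereoisomers)
Conditions: BnBr, K2CO3, DMF, 23 °C
Reagents that add atoms: benzyl bromide, BrCc1ccccc1
Why: Only the phenol is acidic enough for K2CO3, so the Williamson benzylation should be selective for the phenolic oxygen over the three alcohols.

Step 10
Reactants: 12 [5-(benzyloxy)-2-{[3-(benzyloxy)-4-(1-hydroxyethyl)phenyl]methyl}-4-(1-hydroxyethyl)phenyl]methanol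
Product: 13 1-[2-(benzyloxy)-4-({4-(benzyloxy)-2-[(tert-butyldimethylsilyloxy)methyl]-5-(1-hydroxyethyl)phenyl}methyl)phenyl]ethanol (mixture of stereoisomers)
Conditions: TBSCl, imidazole, CH2Cl2, 0 °C
Reagents that add atoms: tert-butyldimethylsilyl chloride, CC(C)(C)[Si](C)(C)Cl
Why: Silylation with a bulky chlorosilane distinguishes the unhindered primary benzylic alcohol from the two secondary alcohols that are flanked by ortho-benzyloxy groups.

Step 11
Reactants: 13 1-[2-(benzyloxy)-4-({4-(benzyloxy)-2-[(tert-butyldimethylsilyloxy)methyl]-5-(1-hydroxyethyl)phenyl}methyl)phenyl]ethanol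
Product: 14 1-[2-(benzyloxy)-4-({5-acetyl-4-(benzyloxy)-2-[(tert-butyldimethylsilyloxy)methyl]phenyl}methyl)phenyl]ethanone
Conditions: Dess–Martin periodinane, CH2Cl2, 23 °C
Reagents that add atoms: none
Why: Dess–Martin oxidation of both secondary benzylic alcohols restores the two acetyl groups and erases the uncontrolled stereocentres; the silyl and benzyl ethers and the diarylmethane CH2 are inert to the periodinane.

Step 12
Reactants: 15 1-bromo-4-methylpentane
Product: 16 4-methylpentylmagnesium bromide
Conditions: Mg turnings, I2 (cat.), Et2O, reflux
Reagents that add atoms: magnesium, [Mg]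
Why: Grignard reagent formation by insertion of magnesium into the primary C–Br bond, in diethyl ether, the solvent in which the reagent is used in step 13.

Step 13
Reactants: 14 1-[2-(benzyloxy)-4-({5-acetyl-4-(benzyloxy)-2-[(tert-butyldimethylsilyloxy)methyl]phenyl}methyl)phenyl]ethanone; 16 4-methylpentylmagnesium bromide (two equivalents are built into the product, one at each acetyl group)
Product: 17 (2S)-2-[2-(benzyloxy)-4-({4-(benzyloxy)-2-[(tert-butyldimethylsilyloxy)methyl]-5-[(2S)-2-hydroxy-6-methylheptan-2-yl]phenyl}methyl)phenyl]-6-methylheptan-2-ol
Conditions: 2,4-di-tert-butyl-6-({[(1R,2R)-2-(dimethylamino)cyclohexyl](methyl)amino}methyl)phenol (2.2 equiv), 16 (4.6 equiv, Et2O), PhMe, −80 °C; then 14 in PhMe, slow addition; aq. NH4Cl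
Reagents that add atoms: 4-methylpentylmagnesium bromide (the second equivalent of 16, which alkylates the second acetyl group), CC(C)CCC[Mg]Br
Why: The ligand phenol is first deprotonated by 16 to a magnesium phenoxide held by both nitrogens and the oxygen; this chelate takes up a further molecule of 16 and the ketone oxygen, and the 4-methylpentyl group passes to the carbonyl carbon through a cyclic array in which the flat aryl group and the small methyl group occupy different pockets of the cyclohexanediamine scaffold. The closest known reaction type is the ligand-mediated enantioselective 1,2-addition of alkyl Grignard reagents to aryl methyl ketones, applied here once at each of the two acetyl groups of 14, so that two equivalents of 16 end up in 17 and two carbinol C–CH2 bonds are formed. No ring is closed. Each new stereocentre (the carbinol carbon on C1 of ring A and that on C3' of ring B) is set by the ligand alone, which should deliver the alkyl group to the Si face and so give S at both; the sites lie nine bonds apart across the CH2 bridge and cannot influence each other. The step needs enantioface selectivity at each carbonyl and chemoselectivity for addition over enolisation, beta-hydride reduction and unligated background addition; low temperature, toluene as main solvent and slow addition of 14 to the preformed complex serve the second need, and the like surroundings of the two acetyl groups (each ortho to a benzyloxy group, neither conjugated with the other ring) serve the first. Because the two additions are independent, most wrong-face addition should end up in the (R,S) and (S,R) diastereomers, which chromatography can remove, so the (S,S) product should be enantiomerically purer than a single addition would make it. The benzyl and silyl ethers offer the Grignard reagent no acidic or electrophilic site.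

Step 14
Reactants: 17 (2S)-2-[2-(benzyloxy)-4-({4-(benzyloxy)-2-[(tert-butyldimethylsilyloxy)methyl]-5-[(2S)-2-hydroxy-6-methylheptan-2-yl]phenyl}methyl)phenyl]-6-methylheptan-2-ol
Product: 18 5-({2-[(tert-butyldimethylsilyloxy)methyl]-4-hydroxy-5-[(2S)-2-hydroxy-6-methylheptan-2-yl]phenyl}methyl)-2-[(2S)-2-hydroxy-6-methylheptan-2-yl]phenol
Conditions: H2 (1 atm), Pd/C, EtOAc, 23 °C
Reagents that add atoms: none
Why: Hydrogenolysis should cleave the two aryl O–CH2Ph bonds far faster than any other benzylic C–O bond; a neutral aprotic solvent and interruption after two equivalents of hydrogen should preserve the silyl ether and the tertiary carbinols, whose configuration is not touched.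

Step 15
Reactants: 18 5-({2-[(tert-butyldimethylsilyloxy)methyl]-4-hydroxy-5-[(2S)-2-hydroxy-6-methylheptan-2-yl]phenyl}methyl)-2-[(2S)-2-hydroxy-6-methylheptan-2-yl]phenol
Product: 19 Disydonol C, 4-({3-hydroxy-4-[(2S)-2-hydroxy-6-methylheptan-2-yl]phenyl}methyl)-2-[(2S)-2-hydroxy-6-methylheptan-2-yl]-5-(hydroxymethyl)phenol
Conditions: TBAF, THF, 0 to 23 °C; aq. NH4Cl
Reagents that add atoms: none
Why: Fluoride-induced cleavage of the Si–O bond frees the hydroxymethyl group under non-acidic conditions, so the acid-labile ortho-hydroxyaryl carbinols should neither ionise nor lose configuration.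

## Compound list

1 | 5-hydroxy-2-methylbenzoic acid | Cc1ccc(O)cc1C(=O)O | starting material
2 | methyl 5-hydroxy-2-methylbenzoate | COC(=O)c1cc(O)ccc1C | intermediate
3 | methyl 5-acetoxy-2-methylbenzoate | COC(=O)c1cc(OC(C)=O)ccc1C | intermediate (not isolated)
4 | methyl 4-acetyl-5-hydroxy-2-methylbenzoate | COC(=O)c1cc(O)c(C(C)=O)cc1C | intermediate
5 | methyl 4-acetyl-2-methyl-5-(pivaloyloxy)benzoate | COC(=O)c1cc(OC(=O)C(C)(C)C)c(C(C)=O)cc1C | intermediate
6 | methyl 4-acetyl-2-(bromomethyl)-5-(pivaloyloxy)benzoate | COC(=O)c1cc(OC(=O)C(C)(C)C)c(C(C)=O)cc1CBr | intermediate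
7 | 1-(4-bromo-2-hydroxyphenyl)ethanone | CC(=O)c1ccc(Br)cc1O | starting material
8 | 1-[2-(benzyloxy)-4-bromophenyl]ethanone | CC(=O)c1ccc(Br)cc1OCc1ccccc1 | intermediate
9 | 1-[2-(benzyloxy)-4-(4,4,5,5-tetramethyl-1,3,2-dioxaborolan-2-yl)phenyl]ethanone | CC(=O)c1ccc(B2OC(C)(C)C(C)(C)O2)cc1OCc1ccccc1 | intermediate
10 | methyl 4-acetyl-2-{[4-acetyl-3-(benzyloxy)phenyl]methyl}-5-(pivaloyloxy)benzoate | COC(=O)c1cc(OC(=O)C(C)(C)C)c(C(C)=O)cc1Cc1ccc(C(C)=O)c(OCc2ccccc2)c1 | intermediate
11 | 4-{[3-(benzyloxy)-4-(1-hydroxyethyl)phenyl]methyl}-2-(1-hydroxyethyl)-5-(hydroxymethyl)phenol, mixture of stereoisomers | CC(O)c1ccc(Cc2cc(C(C)O)c(O)cc2CO)cc1OCc1ccccc1 | intermediate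
12 | [5-(benzyloxy)-2-{[3-(benzyloxy)-4-(1-hydroxyethyl)phenyl]methyl}-4-(1-hydroxyethyl)phenyl]methanol, mixture of stereoisomers | CC(O)c1ccc(Cc2cc(C(C)O)c(OCc3ccccc3)cc2CO)cc1OCc1ccccc1 | intermediate
13 | 1-[2-(benzyloxy)-4-({4-(benzyloxy)-2-[(tert-butyldimethylsilyloxy)methyl]-5-(1-hydroxyethyl)phenyl}methyl)phenyl]ethanol, mixture of stereoisomers | CC(O)c1ccc(Cc2cc(C(C)O)c(OCc3ccccc3)cc2CO[Si](C)(C)C(C)(C)C)cc1OCc1ccccc1 | intermediate
14 | 1-[2-(benzyloxy)-4-({5-acetyl-4-(benzyloxy)-2-[(tert-butyldimethylsilyloxy)methyl]phenyl}methyl)phenyl]ethanone | CC(=O)c1ccc(Cc2cc(C(C)=O)c(OCc3ccccc3)cc2CO[Si](C)(C)C(C)(C)C)cc1OCc1ccccc1 | intermediate (precursor of the key step)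
15 | 1-bromo-4-methylpentane | CC(C)CCCBr | starting material
16 | 4-methylpentylmagnesium bromide | CC(C)CCC[Mg]Br | intermediate
17 | (2S)-2-[2-(benzyloxy)-4-({4-(benzyloxy)-2-[(tert-butyldimethylsilyloxy)methyl]-5-[(2S)-2-hydroxy-6-methylheptan-2-yl]phenyl}methyl)phenyl]-6-methylheptan-2-ol | CC(C)CCC[C@](C)(O)c1ccc(Cc2cc([C@@](C)(O)CCCC(C)C)c(OCc3ccccc3)cc2CO[Si](C)(C)C(C)(C)C)cc1OCc1ccccc1 | intermediate (product of the key step)
18 | 5-({2-[(tert-butyldimethylsilyloxy)methyl]-4-hydroxy-5-[(2S)-2-hydroxy-6-methylheptan-2-yl]phenyl}methyl)-2-[(2S)-2-hydroxy-6-methylheptan-2-yl]phenol | CC(C)CCC[C@](C)(O)c1ccc(Cc2cc([C@@](C)(O)CCCC(C)C)c(O)cc2CO[Si](C)(C)C(C)(C)C)cc1O | intermediate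
19 | Disydonol C | CC(C)CCC[C@](C)(O)c1ccc(Cc2cc([C@@](C)(O)CCCC(C)C)c(O)cc2CO)cc1O | target

## Step count and least certain steps

Total: 15 steps. Longest linear sequence: 12 steps (steps 1, 2, 3, 4, 7, 8, 9, 10, 11, 13, 14, 15).

**Step 13 (key step).** Facial selectivity may be poor at one or both ketones, because magnesium can chelate between the carbonyl and the ortho-benzyloxy oxygen and add without the ligand. Enolisation or beta-hydride reduction may also lower conversion. The fallback replaces face selection by a stereospecific sequence. From 14, asymmetric transfer hydrogenation (RuCl[(R,R)-TsDPEN](p-cymene), HCO2H/Et3N, using the catalyst antipode that gives (R)-1-arylethanols) would give the (R,R)-bis(1-arylethanol) F1. N,N-Diisopropylcarbamoyl chloride and Et3N would give the bis(carbamate) F2. Deprotonation of both benzylic C–H bonds with s-BuLi in Et2O at −78 °C, addition of 4,4,5,5-tetramethyl-2-(4-methylpentyl)-1,3,2-dioxaborolane F3 (from 16 and 2-isopropoxy-4,4,5,5-tetramethyl-1,3,2-dioxaborolane) and warming would bring about 1,2-migration to the bis(tertiary boronic ester) F4. The stereochemical course is retention when boron captures the carbanion and inversion at the carbon that loses the carbamate, so (R)-carbamates lead to (S)-carbinols. Oxidation with NaOH/H2O2 proceeds with retention and gives 17, where the fallback rejoins the route.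

**Step 2.** The acyl group may migrate to C6 or between molecules, and hot AlCl3 may partly cleave the methyl ester. Fallback: from 2, bromination ortho to the hydroxyl (NBS, MeCN; para position blocked, C6 crowded) would give methyl 4-bromo-5-hydroxy-2-methylbenzoate F5. Stille coupling with tributyl(1-ethoxyvinyl)stannane (Pd(PPh3)4, toluene, 100 °C) would give methyl 4-(1-ethoxyvinyl)-5-hydroxy-2-methylbenzoate F6, which aqueous HCl hydrolyses in the work-up to 4.

**Step 4.** Bromination may run on to the dibromomethyl stage before the starting material is consumed, and some ionic bromination next to the ketone may occur if HBr builds up. Fallback: from 5, excess NBS would drive the benzylic position fully to methyl 4-acetyl-2-(dibromomethyl)-5-(pivaloyloxy)benzoate F7. Selective removal of one bromine with diethyl phosphite and N,N-diisopropylethylamine in THF would then give 6.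

**Step 7.** The benzylic bromide may hydrolyse (and then lactonise onto the ester). The pivalate may be lost before coupling, letting the phenoxide alkylate another molecule of bromide. Homocoupling is also possible. Fallback: a base-free Negishi coupling. From 6, zinc dust with LiCl in THF would give {[5-acetyl-2-(methoxycarbonyl)-4-(pivaloyloxy)phenyl]methyl}zinc bromide F8, which would be coupled with the aryl bromide 8 (Pd(OAc)2, SPhos, THF) to give 10.

**Step 14.** Hydrogenolysis may go on to cleave a tertiary benzylic C–O bond once the neighbouring phenol is free, or the silyloxymethyl C–O bond, and acidic sites on the catalyst may trigger dehydration. Fallback: move the hydrogenolysis to a stage without carbinols. From 14, H2 over Pd/C would give the bis(phenol) diketone F9. Allyl bromide and K2CO3 would give the bis(allyl ether) diketone F10. The conditions of step 13 would give the (S,S)-bis(allyl ether) bis(carbinol) F11. Deallylation with Pd(PPh3)4 and morpholine would give 18.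

## Further compounds

F1 | step 13 | (1R)-1-[2-(benzyloxy)-4-({4-(benzyloxy)-2-[(tert-butyldimethylsilyloxy)methyl]-5-[(1R)-1-hydroxyethyl]phenyl}methyl)phenyl]ethanol | C[C@@H](O)c1ccc(Cc2cc([C@@H](C)O)c(OCc3ccccc3)cc2CO[Si](C)(C)C(C)(C)C)cc1OCc1ccccc1
F2 | step 13 | bis(N,N-diisopropylcarbamate) of F1 | C[C@@H](OC(=O)N(C(C)C)C(C)C)c1ccc(Cc2cc([C@@H](C)OC(=O)N(C(C)C)C(C)C)c(OCc3ccccc3)cc2CO[Si](C)(C)C(C)(C)C)cc1OCc1ccccc1
F3 | step 13 | 4,4,5,5-tetramethyl-2-(4-methylpentyl)-1,3,2-dioxaborolane | CC(C)CCCB1OC(C)(C)C(C)(C)O1
F4 | step 13 | bis(tertiary pinacol boronic ester) corresponding to 17 (boron in place of each carbinol oxygen) | CC(C)CCC[C@](C)(B1OC(C)(C)C(C)(C)O1)c1ccc(Cc2cc([C@@](C)(B3OC(C)(C)C(C)(C)O3)CCCC(C)C)c(OCc3ccccc3)cc2CO[Si](C)(C)C(C)(C)C)cc1OCc1ccccc1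
F5 | step 2 | methyl 4-bromo-5-hydroxy-2-methylbenzoate | COC(=O)c1cc(O)c(Br)cc1C
F6 | step 2 | methyl 4-(1-ethoxyvinyl)-5-hydroxy-2-methylbenzoate | COC(=O)c1cc(O)c(C(=C)OCC)cc1C
F7 | step 4 | methyl 4-acetyl-2-(dibromomethyl)-5-(pivaloyloxy)benzoate | COC(=O)c1cc(OC(=O)C(C)(C)C)c(C(C)=O)cc1C(Br)Br
F8 | step 7 | {[5-acetyl-2-(methoxycarbonyl)-4-(pivaloyloxy)phenyl]methyl}zinc bromide | COC(=O)c1cc(OC(=O)C(C)(C)C)c(C(C)=O)cc1C[Zn]Br
F9 | step 14 | 1-[4-({5-acetyl-2-[(tert-butyldimethylsilyloxy)methyl]-4-hydroxyphenyl}methyl)-2-hydroxyphenyl]ethanone | CC(=O)c1ccc(Cc2cc(C(C)=O)c(O)cc2CO[Si](C)(C)C(C)(C)C)cc1O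
F10 | step 14 | 1-[4-({5-acetyl-4-(allyloxy)-2-[(tert-butyldimethylsilyloxy)methyl]phenyl}methyl)-2-(allyloxy)phenyl]ethanone | CC(=O)c1ccc(Cc2cc(C(C)=O)c(OCC=C)cc2CO[Si](C)(C)C(C)(C)C)cc1OCC=C
F11 | step 14 | (S,S)-bis(allyl ether) analogue of 17 | CC(C)CCC[C@](C)(O)c1ccc(Cc2cc([C@@](C)(O)CCCC(C)C)c(OCC=C)cc2CO[Si](C)(C)C(C)(C)C)cc1OCC=C
A1 | alternative 1 | ring B methyl benzoate with both phenol/carbinol pairs bridged as diisopropylsilylenes, (S,S) | COC(=O)c1cc2O[Si](C(C)C)(C(C)C)O[C@@](C)(CCCC(C)C)c2cc1Cc1ccc2c(c1)O[Si](C(C)C)(C(C)C)O[C@@]2(C)CCCC(C)C
A2 | alternative 1 | (S)-3,7-dimethyloct-1-yn-3-ol | CC(C)CCC[C@](C)(O)C#C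
A3 | alternative 1 | silicon-tethered 2-pyrone–alkyne precursor (pyrone C3–O–Si(iPr)2–O–carbinol of A2; ester at C5; ring A benzyl group at C6) | COC(=O)c1cc(O[Si](C(C)C)(C(C)C)O[C@@](C)(CCCC(C)C)C#C)c(=O)oc1Cc1ccc2c(c1)O[Si](C(C)C)(C(C)C)O[C@@]2(C)CCCC(C)C
A4 | alternative 2 | (S,S)-bis(benzoxasilole) | CC(C)CCC[C@]1(C)O[Si](CC)(CC)c2cc(Cc3cc4c(cc3CO[Si](C)(C)C(C)(C)C)[Si](CC)(CC)O[C@@]4(C)CCCC(C)C)ccc21
A5 | alternative 2 | (S,S)-bis-deoxy diol lacking both phenolic hydroxyls, CH2OH as tert-butyldimethylsilyl ether | CC(C)CCC[C@](C)(O)c1ccc(Cc2cc([C@@](C)(O)CCCC(C)C)ccc2CO[Si](C)(C)C(C)(C)C)cc1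
A6 | alternative 2 | bis(diethylhydrosilyl) ether of A5 | CC(C)CCC[C@](C)(O[SiH](CC)CC)c1ccc(Cc2cc([C@@](C)(O[SiH](CC)CC)CCCC(C)C)ccc2CO[Si](C)(C)C(C)(C)C)cc1
A7 | alternative 2 | bis-deoxy diketone, 1-[4-({5-acetyl-2-[(tert-butyldimethylsilyloxy)methyl]phenyl}methyl)phenyl]ethanone | CC(=O)c1ccc(Cc2cc(C(C)=O)ccc2CO[Si](C)(C)C(C)(C)C)cc1
A8 | alternative 3 | protected bis(tertiary neopentyl glycol boronic ester) | CC(C)CCC[C@](C)(B1OCC(C)(C)CO1)c1ccc(Cc2cc([C@@](C)(B3OCC(C)(C)CO3)CCCC(C)C)c(OCc3ccccc3)cc2CO[Si](C)(C)C(C)(C)C)cc1OCc1ccccc1
A9 | alternative 3 | (S)-6-methylheptan-2-yl 2,4,6-triisopropylbenzoate | CC(C)CCC[C@H](C)OC(=O)c1c(C(C)C)cc(C(C)C)cc1C(C)C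
A10 | alternative 3 | diarylmethane bis(arylboronic neopentyl glycol ester), phenols as benzyl ethers, CH2OH as tert-butyldimethylsilyl ether | CC1(C)COB(OC1)c1ccc(Cc2cc(B3OCC(C)(C)CO3)c(OCc3ccccc3)cc2CO[Si](C)(C)C(C)(C)C)cc1OCc1ccccc1
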